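**Retrosynthetic overview**

1. Schisandrone is taken back to its 7-O-benzyl ether; ring B is opened at the C4–C4a bond with C2 returned to the enolate level, and C4 is re-closed onto the C1 oxygen. This gives a 2,5-diaryl-3,4-dimethyl-4,5-dihydrofuran, an isomer of the tetralone in which only C3 is a fixed stereocentre.
2. Feature used: C4 is benzylic to ring C and para to its 4-methoxy group (stabilised cation) and stands γ to the C1 carbonyl (an enolate as leaving group), while C4a of ring A is para to the C7 oxygen; C4 can therefore be ionised and caught at C4a.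
3. The dihydrofuran comes from cyclodehydration of a γ-hydroxy ketone, made from the ring A aryllithium and a 5-aryl-3,4-dimethyl-γ-butyrolactone.
4. The lactone comes from the keto acid of a rhodium-catalysed desymmetrising arylation of meso-2,3-dimethylsuccinic anhydride with the ring C arylzinc; this fixes C3 and the cis-dimethyl pattern.
5. Ring order: rings A and C are bought; the lactone and dihydrofuran rings are temporary; ring B is closed last, in the step that also sets C4 and C2.

Key step: step 7

Remark: step 2 is written for the ligand enantiomer that directs the aryl group to the carbonyl next to the (R)-configured carbon of the meso anhydride.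

**Route**

Step 1
Reactants: 1 2,3-dimethylmaleic anhydride
Product: 2 meso-2,3-dimethylsuccinic anhydride
Conditions: H2 (4 atm), Pd/C (10 wt % Pd on carbon), EtOAc, rt
Reagents that add atoms: none
Why: Heterogeneous syn-hydrogenation delivers both hydrogens to one face of the planar ring alkene, so the methyl groups end cis and the product is the meso anhydride.

Step 2
Reactants: 2 meso-2,3-dimethylsuccinic anhydride; 3 4-bromo-1,2-dimethoxybenzene
Product: 6 (2S,3R)-4-(3,4-dimethoxyphenyl)-2,3-dimethyl-4-oxobutanoic acid, via 3,4-dimethoxyphenyllithium 4 (not isolated), via arylzinc triflate 5 (not isolated)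
Conditions: 3, n-BuLi, THF, −78 °C; Zn(OTf)2, −78 °C → rt; then 2, [Rh(cod)Cl]2 (4 mol %), t-Bu-PHOX (8 mol %; enantiomer chosen for the 2S,3R keto acid), THF, 50 °C; 1 M HCl
Reagents that add atoms: none
Why: Rhodium-catalysed enantioselective desymmetrisation of a meso succinic anhydride with an arylzinc (anhydride cross-coupling, a reaction type with precedent on this anhydride): the chiral catalyst inserts into one of the two enantiotopic acyl C–O bonds and arylates it without touching the two methyl-bearing carbons, so the absolute configuration is set by the choice of carbonyl.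

Step 3
Reactants: 6 (2S,3R)-4-(3,4-dimethoxyphenyl)-2,3-dimethyl-4-oxobutanoic acid
Product: 8 (3S,4R)-5-(3,4-dimethoxyphenyl)-3,4-dimethyloxolan-2-one (both C5 epimers), via hydroxy acid 7 (not isolated)
Conditions: NaBH4, CeCl3·7H2O, MeOH, −40 → 0 °C; then 1 M HCl, rt
Reagents that add atoms: none
Why: Luche reduction of the aryl ketone at low temperature should outrun enolisation at the adjacent methyl-bearing centre, and acid then closes the γ-lactone; the new carbinol centre is left uncontrolled on purpose because step 7 erases it.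

Step 4
Reactants: 9 5-bromo-2-methoxyphenol
Product: 10 2-(benzyloxy)-4-bromo-1-methoxybenzene
Conditions: BnBr, K2CO3, DMF, rt
Reagents that add atoms: benzyl bromide, BrCc1ccccc1
Why: Williamson ether synthesis on the phenol gives the benzyl ether that is removed under neutral conditions at the end.

Step 5
Reactants: 10 2-(benzyloxy)-4-bromo-1-methoxybenzene; 8 (3S,4R)-5-(3,4-dimethoxyphenyl)-3,4-dimethyloxolan-2-one
Product: 12 (2S,3R)-1-[3-(benzyloxy)-4-methoxyphenyl]-4-(3,4-dimethoxyphenyl)-4-hydroxy-2,3-dimethylbutan-1-one (both C4 epimers), via aryllithium 11 (not isolated)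
Conditions: 10, n-BuLi, THF, −78 °C; then 8, −78 °C; sat. NH4Cl
Reagents that add atoms: none
Why: Bromine–lithium exchange and single addition of the aryllithium to the lactone carbonyl (acyl substitution that stops at the hemiketal alkoxide at −78 °C) give the aryl ketone; the C3 centre is not enolisable here and the configuration at C2 is of no consequence.

Step 6
Reactants: 12 (2S,3R)-1-[3-(benzyloxy)-4-methoxyphenyl]-4-(3,4-dimethoxyphenyl)-4-hydroxy-2,3-dimethylbutan-1-one
Product: 14 (4R)-2-[3-(benzyloxy)-4-methoxyphenyl]-5-(3,4-dimethoxyphenyl)-3,4-dimethyl-4,5-dihydrofuran (both C5 epimers), via benzylic mesylate 13 (not isolated)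
Conditions: MsCl, Et3N, CH2Cl2, −20 → 0 °C
Reagents that add atoms: none
Why: Cyclodehydration of a γ-hydroxy ketone: the sulfonylated benzylic carbon is taken by the ketone oxygen (neighbouring-group participation, five-membered ring) and triethylamine removes the C2 proton of the oxocarbenium ion to give the cyclic enol ether, with C3 untouched.

Step 7
Reactants: 14 (4R)-2-[3-(benzyloxy)-4-methoxyphenyl]-5-(3,4-dimethoxyphenyl)-3,4-dimethyl-4,5-dihydrofuran
Product: 17 (2S,3S,4R)-7-(benzyloxy)-4-(3,4-dimethoxyphenyl)-6-methoxy-2,3-dimethyl-3,4-dihydronaphthalen-1(2H)-one, via cyclopropyl ketone 15 (not isolated), via trichlorostannyl enolate 16 (not isolated)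
Conditions: SnCl4 (1.2 equiv), 2,6-di-tert-butyl-4-methylpyridine (1.5 equiv), CH2Cl2 (0.02 M), −78 → −20 °C; then AcOH, THF, −78 °C; aq. NaHCO3
Reagents that add atoms: none
Why: Proposed new method: SnCl4 on the enol-ether oxygen should heterolyse the benzylic C–O bond (leaving group a tin enolate, cation held by the para-methoxy group of ring C), the ion pair collapses reversibly at carbon to the donor–acceptor cyclopropyl ketone 15, whose SnCl4 complex re-opens to the enolate rotamer with ring A cis to the cationic arm, and this closes onto ring A as in a formal homo-Nazarov cyclisation, the hindered pyridine taking the arene proton so that enolate 16 survives until the acetic acid quench. The closest known reactions are the SnCl4-mediated cyclisation of aryl 2-arylcyclopropyl ketones to 4-aryl-1-tetralones and the Lewis-acid Cloke–Wilson interconversion of such ketones with 4,5-dihydrofurans; new is the entry from the enol ether. Ring B is closed at the C4–C4a bond by intramolecular electrophilic aromatic substitution, a cation–arene closure that is 6-endo with respect to the C8a–C4a bond of ring A. C4 is set in that closure: both C5 epimers of 14 give the same planar cation, and the half-chair with the C3 methyl pseudoaxial (avoiding A(1,2) strain with the C2 methyl of the enolate) places the aryl group anti to it, which gives the 3,4-trans relation. C2 is set in the quench: protonation of 16 should occur anti to the pseudoaxial C3 methyl and give the 2,3-cis relation, so C3 is the only stereocentre that has to be carried into the step. The step needs attack at the ring A position para to the benzyloxy group rather than at the hindered position between the two substituents, and ring closure has to win over loss of the C3 proton from the cation, for which the absence of free Brønsted acid and the intramolecular trap are relied on.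

Step 8
Reactants: 17 (2S,3S,4R)-7-(benzyloxy)-4-(3,4-dimethoxyphenyl)-6-methoxy-2,3-dimethyl-3,4-dihydronaphthalen-1(2H)-one
Product: 18 schisandrone, (2S,3S,4R)-4-(3,4-dimethoxyphenyl)-7-hydroxy-6-methoxy-2,3-dimethyl-3,4-dihydronaphthalen-1(2H)-one
Conditions: H2 (1 atm), Pd/C (10 wt % Pd on carbon), EtOAc, rt
Reagents that add atoms: none
Why: Hydrogenolysis of the benzyl ether under neutral conditions should leave the aryl ketone and the epimerisable C2 centre intact.

**Compound list**

1 | 2,3-dimethylmaleic anhydride (3,4-dimethylfuran-2,5-dione) | CC1=C(C)C(=O)OC1=O | starting material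
2 | meso-2,3-dimethylsuccinic anhydride, (3R,4S)-3,4-dimethyloxolane-2,5-dione | O=C1[C@@H](C)[C@@H](C)C(=O)O1 | intermediate
3 | 4-bromo-1,2-dimethoxybenzene | COc1ccc(Br)cc1OC | starting material
4 | (3,4-dimethoxyphenyl)lithium | COc1ccc([Li])cc1OC | intermediate (not isolated)
5 | (3,4-dimethoxyphenyl)zinc trifluoromethanesulfonate | COc1ccc([Zn]OS(=O)(=O)C(F)(F)F)cc1OC | intermediate (not isolated)
6 | (2S,3R)-4-(3,4-dimethoxyphenyl)-2,3-dimethyl-4-oxobutanoic acid | OC(=O)[C@@H](C)[C@@H](C)C(=O)c1ccc(OC)c(OC)c1 | intermediate
7 | (2S,3R)-4-(3,4-dimethoxyphenyl)-4-hydroxy-2,3-dimethylbutanoic acid, both C4 epimers | OC(=O)[C@@H](C)[C@@H](C)C(O)c1ccc(OC)c(OC)c1 | intermediate (not isolated)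
8 | (3S,4R)-5-(3,4-dimethoxyphenyl)-3,4-dimethyloxolan-2-one, both C5 epimers | O=C1[C@@H](C)[C@@H](C)C(O1)c1ccc(OC)c(OC)c1 | intermediate
9 | 5-bromo-2-methoxyphenol | COc1ccc(Br)cc1O | starting material
10 | 2-(benzyloxy)-4-bromo-1-methoxybenzene | COc1ccc(Br)cc1OCc1ccccc1 | intermediate
11 | [3-(benzyloxy)-4-methoxyphenyl]lithium | COc1ccc([Li])cc1OCc1ccccc1 | intermediate (not isolated)
12 | (2S,3R)-1-[3-(benzyloxy)-4-methoxyphenyl]-4-(3,4-dimethoxyphenyl)-4-hydroxy-2,3-dimethylbutan-1-one, both C4 epimers | COc1ccc(cc1OCc1ccccc1)C(=O)[C@@H](C)[C@@H](C)C(O)c1ccc(OC)c(OC)c1 | intermediate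
13 | (2S,3R)-1-[3-(benzyloxy)-4-methoxyphenyl]-4-(3,4-dimethoxyphenyl)-2,3-dimethyl-4-[(methylsulfonyl)oxy]butan-1-one | COc1ccc(cc1OCc1ccccc1)C(=O)[C@@H](C)[C@@H](C)C(OS(C)(=O)=O)c1ccc(OC)c(OC)c1 | intermediate (not isolated)
14 | (4R)-2-[3-(benzyloxy)-4-methoxyphenyl]-5-(3,4-dimethoxyphenyl)-3,4-dimethyl-4,5-dihydrofuran, both C5 epimers | COc1ccc(cc1OCc1ccccc1)C1=C(C)[C@@H](C)C(O1)c1ccc(OC)c(OC)c1 | intermediate
15 | [3-(benzyloxy)-4-methoxyphenyl][(2S)-3-(3,4-dimethoxyphenyl)-1,2-dimethylcyclopropyl]methanone, mixture at C1 and C3 | COc1ccc(cc1OCc1ccccc1)C(=O)C1(C)[C@@H](C)C1c1ccc(OC)c(OC)c1 | intermediate (not isolated)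
16 | trichloro{[(3S,4R)-7-(benzyloxy)-4-(3,4-dimethoxyphenyl)-6-methoxy-2,3-dimethyl-3,4-dihydronaphthalen-1-yl]oxy}stannane | COc1cc2c(cc1OCc1ccccc1)C(O[Sn](Cl)(Cl)Cl)=C(C)[C@@H](C)[C@@H]2c1ccc(OC)c(OC)c1 | intermediate (not isolated)
17 | (2S,3S,4R)-7-(benzyloxy)-4-(3,4-dimethoxyphenyl)-6-methoxy-2,3-dimethyl-3,4-dihydronaphthalen-1(2H)-one | COc1cc2c(cc1OCc1ccccc1)C(=O)[C@@H](C)[C@@H](C)[C@@H]2c1ccc(OC)c(OC)c1 | intermediate
18 | schisandrone, (2S,3S,4R)-4-(3,4-dimethoxyphenyl)-7-hydroxy-6-methoxy-2,3-dimethyl-3,4-dihydronaphthalen-1(2H)-one | COc1cc2c(cc1O)C(=O)[C@@H](C)[C@@H](C)[C@@H]2c1ccc(OC)c(OC)c1 | target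

**Step count and risks**

Total step count: 8. Longest linear sequence: 7 steps (1, 2, 3, 5, 6, 7, 8); step 4 is a side branch.

Steps most likely to fail:

- **Step 7 (proposed new method).** Two processes may go wrong. Ionisation of the enol ether may end in loss of the C3 proton (elimination, which also erases C3) or stall before ring closure. Protonation of the enolate may be poorly face-selective and give the C2 epimer. The fallback uses known chemistry and sets out from 12. The hydroxy ketone 12 is cyclised by a Brønsted-acid dehydrative Friedel–Crafts cycloalkylation of the benzylic alcohol (TfOH 5 mol %, (CF3)2CHOH, 0 °C), the classical cation route to aryltetralins. This should give 17 together with its C2 epimer (2R,3S,4R)-7-(benzyloxy)-4-(3,4-dimethoxyphenyl)-6-methoxy-2,3-dimethyl-3,4-dihydronaphthalen-1(2H)-one F1. F1, or the mixture, is deprotonated with LiN(SiMe3)2 (THF, −78 °C) to the lithium enolate F2, which is protonated kinetically at −78 °C with ethyl salicylate. The fallback comes back to the route at 17.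

- **Step 2.** Discrimination of the two enantiotopic carbonyls may be incomplete, and the centre next to the new ketone may epimerise in the basic medium. The fallback sets out from 2. The anhydride is opened with methanol in the presence of quinidine (or quinine, whichever gives the needed enantiomer; toluene, −55 °C), a known desymmetrising alcoholysis, to the hemiester (2R,3S)-4-methoxy-2,3-dimethyl-4-oxobutanoic acid F3. Its free acid is converted with EtSH, EDC·HCl and DMAP into the thioester methyl (2S,3R)-4-(ethylsulfanyl)-2,3-dimethyl-4-oxobutanoate F4. Fukuyama coupling of F4 with arylzinc 5 (PdCl2(PPh3)2, THF, rt) gives the keto ester methyl (2S,3R)-4-(3,4-dimethoxyphenyl)-2,3-dimethyl-4-oxobutanoate F5. Luche reduction gives the hydroxy ester methyl (2S,3R)-4-(3,4-dimethoxyphenyl)-4-hydroxy-2,3-dimethylbutanoate F6, which lactonises on acidification. The fallback comes back to the route at 8.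

- **Step 5.** A second aryllithium may add to the ring-opened ketone, and the lactone may be enolised instead of attacked. The fallback sets out from 8. The lactone is opened with MeNH(OMe)·HCl and AlMe3 (CH2Cl2, 0 °C) to the Weinreb amide (2S,3R)-4-(3,4-dimethoxyphenyl)-4-hydroxy-N-methoxy-N,2,3-trimethylbutanamide F7. Its hydroxyl is masked as the magnesium alkoxide with i-PrMgCl (1 equiv, THF, −20 °C), and aryllithium 11 is added at −78 °C; the chelated tetrahedral intermediate cannot take a second equivalent. Aqueous work-up brings the fallback back to the route at 12.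

Further compounds
F1 | step 7 | (2R,3S,4R)-7-(benzyloxy)-4-(3,4-dimethoxyphenyl)-6-methoxy-2,3-dimethyl-3,4-dihydronaphthalen-1(2H)-one | COc1cc2c(cc1OCc1ccccc1)C(=O)[C@H](C)[C@@H](C)[C@@H]2c1ccc(OC)c(OC)c1
F2 | step 7 | lithium (3S,4R)-7-(benzyloxy)-4-(3,4-dimethoxyphenyl)-6-methoxy-2,3-dimethyl-3,4-dihydronaphthalen-1-olate | COc1cc2c(cc1OCc1ccccc1)C(O[Li])=C(C)[C@@H](C)[C@@H]2c1ccc(OC)c(OC)c1
F3 | step 2 | (2R,3S)-4-methoxy-2,3-dimethyl-4-oxobutanoic acid | COC(=O)[C@@H](C)[C@@H](C)C(O)=O
F4 | step 2 | methyl (2S,3R)-4-(ethylsulfanyl)-2,3-dimethyl-4-oxobutanoate | COC(=O)[C@@H](C)[C@@H](C)C(=O)SCC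
F5 | step 2 | methyl (2S,3R)-4-(3,4-dimethoxyphenyl)-2,3-dimethyl-4-oxobutanoate | COC(=O)[C@@H](C)[C@@H](C)C(=O)c1ccc(OC)c(OC)c1
F6 | step 2 | methyl (2S,3R)-4-(3,4-dimethoxyphenyl)-4-hydroxy-2,3-dimethylbutanoate, both C4 epimers | COC(=O)[C@@H](C)[C@@H](C)C(O)c1ccc(OC)c(OC)c1
F7 | step 5 | (2S,3R)-4-(3,4-dimethoxyphenyl)-4-hydroxy-N-methoxy-N,2,3-trimethylbutanamide, both C4 epimers | CON(C)C(=O)[C@@H](C)[C@@H](C)C(O)c1ccc(OC)c(OC)c1
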